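**Conventions.** Atom numbering for every compound: ring C1 (methyl-bearing), C2, C3 (CH2), C4 (carries the chain), C5 (2-methylbutanoate oxygen), C6 (hydroxyl); chain C7(=C14H2)–C8(angelate oxygen)–C9H2–C10–C11(CH3)2. Compounds are numbered 1–33 in the order in which they appear in the steps; the full list follows step 24.

Remark: the C5 acyl group is read from the target structure as (R)-2-methylbutanoyl and comes from (R)-2-methylbutanoic acid 29.
Remark: alcohol 17 is carried as a mixture of C1 epimers (C1 undefined in its SMILES), because C1 becomes a carbonyl carbon in step 13.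

## Analysis of the target

Target 33 is a bisabolane-type diester: one cyclohexane ring (C1–C6) with a methyl group and an epoxide at C1–C2, a free hydroxyl at C6, an (R)-2-methylbutanoate at C5 and, at C4, the chain C7(=C14H2)–C8(O-angeloyl)–C9H2–C10–C11 that ends in a dimethyloxirane. There are eight stereocentres: C1 (R), C2 (S), C4 (S), C5 (R) and C6 (R) on the ring, C8 (S) and C10 (R) in the chain, and the (R) α-carbon of the C5 acyl group. On the ring, the epoxide oxygen, the C6 hydroxyl, the C5 acyloxy group and the C4 chain all lie on one face, so C4–C5–C6–C1/C2 is an all-cis array. C8 and C10 are insulated from the ring and from each other and need reagent control. Sensitive groups are the (Z)-angelate (isomerises to the tiglate), the cis-vicinal hydroxy ester (acyl migration from C5 to C6 under base), two trisubstituted epoxides (acid), the epimerisable acyl α-carbon, and the 1,1-disubstituted alkene between C4 and C8. The hard points are the all-cis ring array with the bulky C4 chain cis to its oxygenated neighbour, telling the C5 and C6 oxygens apart, and making C7=C14 without olefinating a ketone flanked by two stereocentres. The strategy rests on the position of that methylene group: C7=C14 sits on ring carbon C4, which is where an allylsilane with silicon on C14 leaves its double bond after reacting through its γ-carbon C4. The bond C3–C4 can therefore be made by conjugate allylation of a C1 vinyl ketone, which closes the ring in the same event.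

## Retrosynthetic reasoning

**33 ⇒ 32 (C10–C11 epoxide).** The acid-labile side-chain epoxide is made last. In 32 the ring alkene is already epoxidised, the angelate alkene is electron-poor and C7=C14 is hindered and 1,1-disubstituted, so a chiral dioxirane has only one electron-rich trisubstituted alkene to attack. The forward reaction must set C10 by reagent control.

**32 ⇒ 31 (C1–C2 epoxide).** The ring epoxide is cis to the C6 hydroxyl, so a hydroxyl-directed epoxidation of the allylic alcohol 31 sets C1 and C2 from C6.

**31 ⇒ 30 ⇒ 28 ⇒ 27 (C6–H bond, C5–O ester bond).** The two ring oxygens are distinguished by oxidation level: only C6–OH in diol 27 is allylic and can be oxidised selectively to the enone 28. The remaining C5 hydroxyl is then the only free hydroxyl. It is esterified with 29 with inversion, which both installs the ester and turns C5 into the configuration of the target (see the key disconnection). 1,2-Reduction of 30 anti to the axial C5 ester then returns C6–OH on the required face. Direct mono-acylation of a 5,6-diol was not relied on, because the allylic C6 hydroxyl is the more accessible one.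

**27 ⇒ 26 ⇒ 23 ⇒ 22 (C8–O ester bond, acetonide).** The angelate is attached at 23, where C8–OH is the only free hydroxyl, and before the diol is unmasked. Fluoride desilylation thus occurs while no ester is present, and no selectivity between C8–OH and C6–OH is ever needed.

**22 ⇒ 21 ⇒ 19 (C1–CH3 bond).** The C1 methyl and the C1=C2 alkene come from the ketone 19 through its C1–C2 enol triflate 21 and a methyl cross-coupling. The forward step needs kinetic enolisation away from the oxygenated C6.

**19 ⇒ 18 (C3–C4 bond, ring closure; key disconnection).** Cutting C3–C4 opens the ring to the allylsilane vinyl ketone 18. One bond-forming event then makes the ring, the C4 stereocentre and the C7=C14 alkene. The chair for this closure decides the configuration that C5 must have in 18. With the C7 arm equatorial, the axial substituent on C5 is the one that nearly eclipses the reacting C4=C7 bond and faces the cis CH2SiMe3 group. Allylic 1,3-strain therefore demands C5–H axial and C5–O equatorial, which places the new arm trans to the C5 oxygen. A precursor with the C5 configuration of the target would have to react through the chair with the C5 oxygen in that eclipsed position, and the all-cis ring cannot be expected directly. Compound 18 therefore carries C5 in the (S) configuration (C6 as in the target) as a trans-acetonide, which can bridge only two equatorial oxygens and so locks this chair. C5 is inverted later, in the esterification 28 ⇒ 30.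

**18 ⇒ 17 ⇒ 16 ⇒ 15 (C1–C2 bond).** The polymerisable vinyl ketone is made last before the key step, from the primary alcohol 15 by oxidation, vinyl addition and oxidation.

**15 ⇒ 13 + 14; 13 ⇒ 12 ⇒ 11 ⇒ 9 (C7–C14 bond, C4=C7 geometry).** The allylsilane comes from the (Z)-alkenyl iodide by cross-coupling with 14. The iodide comes from the propargylic alcohol 9 by hydroxyl-directed trans-hydrostannation and iododestannylation. A direct anti-carbomagnesiation of 9 with 14 was not used, because it passes through a C4–magnesium species with the C5 oxygen in β-position, which can eliminate to an allene.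

**9 ⇒ 8 ⇒ 4 + 6 (C7–C8 bond, C8 stereocentre).** The acetylide of 4 is acylated with the Weinreb amide 6 (from acid 5), and C8 is set by asymmetric transfer hydrogenation of the ynone 8.

**4 ⇒ 3 ⇒ 2 ⇒ 1 (C4–C7 bond).** The alkyne comes from the aldehyde 3 by one-carbon homologation. Compound 3 derives from the C2-symmetric, tartrate-derived diol 1, whose two ends are equivalent, so mono-protection needs no regiocontrol. All aldehydes on a trans-dioxolane (3, 16) are the thermodynamically preferred epimers and should not epimerise.

## Alternatives that were turned down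

**Alternative 1:** The ring oxygens C5/C6 are traced back to an arene. The key step is a whole-cell toluene-dioxygenase cis-dihydroxylation of 4-iodotoluene A1, giving the diene diol A2. In its favour, one step from a commodity arene delivers the ring, the C1 methyl, both ring carbinols as an enantio-enriched cis-diol, and an iodide at C4 for attaching C7. Against it for this target: after the chain is coupled at C4, the C3=C4 bond of a cross-conjugated triene must be reduced regio- and face-selectively to create C4, while C1=C2 and C7=C14 survive. Diene diols such as A2 aromatise easily by dehydration. para-Disubstituted arenes are oxidised with less regio- and enantiocontrol than monosubstituted ones, and fermentation capacity is required. On the C5/C6 relationship this route is stronger than the chosen one, which has to invert C5 and regenerate C6. The chosen strategy offers instead a C4 centre set in the ring-forming step and a C7=C14 alkene that needs no selective reduction around it.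

**Alternative 2:** The ring is cut at C4–C5 and C2–C3. The key step is an endo Diels–Alder addition of (E)-1-acetoxy-3-methylbuta-1,3-diene A3 to 3-acryloyloxazolidin-2-one A4 on a divalent copper bis(oxazoline) Lewis acid (from Cu(OTf)2), giving the cycloadduct A5. In its favour, it is catalytic and asymmetric, and the endo rule gives the C4/C5 cis pair directly, which the chair cyclisation of the chosen route cannot deliver. Against it: A5 has its alkene at C1=C6 and no oxygen at C6, so an allylic oxygenation with alkene transposition and face control is still needed. The whole chain must be grown from the C4 acyl group, and methylenation of a C7 ketone next to the epimerisable C4 invites drift to the trans isomer. C8 needs a further asymmetric step, and the acetate must be exchanged for the 2-methylbutanoate. The ring arrives faster, but the chain costs many steps. The chosen strategy brings the complete chain with C8 set by catalyst control and makes C7=C14 without carbonyl olefination.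

**Alternative 3:** The ring is cut at C1–C6. The key step is an intramolecular Nozaki–Hiyama–Kishi reaction of the open-chain (Z)-alkenyl iodide aldehyde A6 with CrCl2 and catalytic NiCl2, giving the ring allylic alcohol A7, which is identical with compound 31 of the present route. In its favour, the closure is chemoselective, tolerates both esters and lands two steps from the target, so its endgame is shorter than the chosen one. Against it: the C6 configuration is created in the closure, next to an α-acyloxy aldehyde for which Felkin and chelate pathways compete. A6 needs the C4/C5 syn pair and C8 from acyclic stereocontrol, and an α-acyloxy aldehyde with a β-branch is prone to epimerisation, acyl migration and β-elimination. Stoichiometric chromium is also needed. The chosen strategy places its stereochemical risk in a ring closure with a single accessible chair and takes the ring oxygens from the chiral pool.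

Key step: step 14

## Route

Step 1
Reactants: 1 (4S,5S)-2,2-dimethyl-1,3-dioxolane-4,5-dimethanol
Product: 2 mono-PMB ether [(4S,5S)-5-{[(4-methoxybenzyl)oxy]methyl}-2,2-dimethyl-1,3-dioxolan-4-yl]methanol
Conditions: NaH (1.0 equiv), THF/DMF, 0 °C; PMBCl, Bu4NI (cat.), 0 → 23 °C
Reagents that add atoms: 4-methoxybenzyl chloride, COc1ccc(CCl)cc1
Why: Williamson etherification of a C2-symmetric diol whose two hydroxyls are equivalent, so mono-alkylation needs no regiocontrol; bis-ether and unreacted diol are separated and the diol recycled.

Step 2
Reactants: 2 mono-PMB ether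
Product: 3 aldehyde (4R,5S)-5-{[(4-methoxybenzyl)oxy]methyl}-2,2-dimethyl-1,3-dioxolane-4-carbaldehyde (the CHO carbon is C4)
Conditions: Dess–Martin periodinane, NaHCO3, CH2Cl2, 0 → 23 °C
Reagents that add atoms: none
Why: Dess–Martin oxidation of the primary alcohol under buffered conditions; the aldehyde sits on a trans-disubstituted dioxolane, the thermodynamically preferred arrangement, so C5 should keep its configuration.

Step 3
Reactants: 3 aldehyde
Product: 4 alkyne (4S,5S)-4-ethynyl-5-{[(4-methoxybenzyl)oxy]methyl}-2,2-dimethyl-1,3-dioxolane (C4≡C7)
Conditions: dimethyl (1-diazo-2-oxopropyl)phosphonate, K2CO3, MeOH, 0 → 23 °C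
Reagents that add atoms: dimethyl (1-diazo-2-oxopropyl)phosphonate, CC(=O)C(=[N+]=[N-])P(=O)(OC)OC
Why: Ohira–Bestmann form of the Seyferth–Gilbert homologation: methanolysis of the reagent gives the diazomethylphosphonate anion, which olefinates the aldehyde; loss of N2 and a 1,2-hydrogen shift give the alkyne. The mild base cannot erode a trans-dioxolane aldehyde.

Step 4
Reactants: 5 4-methylpent-3-enoic acid
Product: 6 N-methoxy-N,4-dimethylpent-3-enamide
Conditions: MeNHOMe·HCl, EDC·HCl, N-methylmorpholine, CH2Cl2, 0 → 23 °C
Reagents that add atoms: N,O-dimethylhydroxylamine hydrochloride, CNOC.Cl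
Why: Carbodiimide amide coupling to the Weinreb amide; the weak amine base should leave the β,γ-alkene out of conjugation.

Step 5
Reactants: 4 alkyne; 6 Weinreb amide
Product: 8 ynone (C4≡C7–C8(=O)–C9H2–C10=C11), via lithium acetylide 7 (not isolated)
Conditions: n-BuLi (1.05 equiv), THF, −78 °C; then 6, −78 → −20 °C; cold aq. NH4Cl
Reagents that add atoms: none
Why: Weinreb ketone synthesis forming C7–C8: the acetylide adds once and the chelated tetrahedral adduct survives until the cold quench, which also protonates the released amine before it can add to the ynone.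

Step 6
Reactants: 8 ynone
Product: 9 (8S)-propargylic alcohol
Conditions: Ru[(S,S)-TsDPEN](p-cymene) (2 mol %), i-PrOH, 23 °C, no added base
Reagents that add atoms: none
Why: Noyori asymmetric transfer hydrogenation of an alkynyl ketone; the alkyne takes the place of the aryl group of an aryl ketone, so the (S,S) ligand should deliver the (S) carbinol at C8 under catalyst control. The base-free amido complex should leave the skipped C9 methylene unisomerised.

Step 7
Reactants: 9 propargylic alcohol
Product: 11 (Z)-alkenyl iodide (iodine on C7, cis to C5), via alkenylstannane 10 (not isolated)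
Conditions: [Cp*RuCl]4 (2.5 mol %), Bu3SnH (1.05 equiv), CH2Cl2, 23 °C; then I2 (1.1 equiv), −78 → 0 °C
Reagents that add atoms: iodine, II
Why: Hydroxyl-directed ruthenium-catalysed trans-hydrostannation puts tin on C7, the alkyne carbon next to the free C8 hydroxyl (hydrogen bond to the Ru–Cl unit), and hydrogen anti on C4; iododestannylation retains the geometry. No metal is ever placed on C4, where the β-oxygen at C5 could leave to give an allene.

Step 8
Reactants: 11 alkenyl iodide
Product: 12 C8 tert-butyldimethylsilyl ether
Conditions: TBSOTf, 2,6-lutidine, CH2Cl2, −78 → 0 °C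
Reagents that add atoms: tert-butyldimethylsilyl trifluoromethanesulfonate, CC(C)(C)[Si](C)(C)OS(=O)(=O)C(F)(F)F
Why: Silylation of the hindered allylic alcohol with the silyl triflate; C8–O must be masked through the Grignard, Lewis acid and enolate steps.

Step 9
Reactants: 12 silyl ether
Product: 13 C1 primary alcohol
Conditions: DDQ, CH2Cl2/pH 7 buffer (10:1), 0 °C
Reagents that add atoms: none
Why: Oxidative cleavage of the p-methoxybenzyl ether (hydride abstraction, then hydrolysis of the oxocarbenium ion); silyl ether, acetonide, alkenyl iodide and the trisubstituted alkene are inert, and no allylsilane is present yet.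

Step 10
Reactants: 13 alkenyl iodide alcohol; 14 (trimethylsilyl)methylmagnesium chloride
Product: 15 (Z)-allylsilane primary alcohol
Conditions: Pd(PPh3)4 (5 mol %), 14 (3 equiv), THF, 23 → 45 °C
Reagents that add atoms: none
Why: Kumada–Corriu coupling: oxidative addition of zerovalent palladium to the alkenyl iodide, transmetalation and reductive elimination with retention, so CH2SiMe3 ends up cis to C5. One equivalent of 14 is consumed by the free hydroxyl.

Step 11
Reactants: 15 allylsilane alcohol
Product: 16 C1 aldehyde
Conditions: Dess–Martin periodinane, NaHCO3, CH2Cl2, 0 °C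
Reagents that add atoms: none
Why: Buffered Dess–Martin oxidation; the trans-dioxolane again protects the α-centre (C6) from epimerisation and the neutral medium spares the allylsilane.

Step 12
Reactants: 16 aldehyde
Product: 17 C1 vinyl carbinol (mixture of C1 epimers)
Conditions: CH2=CHMgBr, THF, −78 °C
Reagents that add atoms: vinylmagnesium bromide, C=C[Mg]Br
Why: Grignard 1,2-addition forming C1–C2; both epimers serve because C1 is oxidised in the next step.

Step 13
Reactants: 17 vinyl carbinol
Product: 18 allylsilane vinyl ketone (5S,6R,8S; trans-acetonide)
Conditions: Dess–Martin periodinane, NaHCO3, CH2Cl2, 0 °C; used at once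
Reagents that add atoms: none
Why: Dess–Martin oxidation of the secondary allylic alcohol merges the C1 epimers into the vinyl ketone; the product is a polymerisable Michael acceptor and goes straight into step 14.

Step 14
Reactants: 18 allylsilane vinyl ketone
Product: 19 cyclohexanone (4S,5S,6R,8S) with trans-fused acetonide, C4 chain and C7=C14 methylene
Conditions: EtAlCl2 (1.2 equiv), PhMe, −78 °C; aq. NaHCO3
Reagents that add atoms: none
Why: EtAlCl2 binds the C1 carbonyl of the s-trans enone and the allylsilane attacks C3 through its γ-carbon C4, anti to the C14–Si bond. The β-silyl cation at C7 then loses Me3Si as Me3SiCl, which places the alkene regiospecifically at C7=C14 and leaves the C1–C2 aluminium enolate, protonated on work-up. This is an intramolecular Hosomi–Sakurai conjugate allylation, a known way to annulate allylsilanes onto enones. The ring closes in a 6-endo-trig mode with respect to the enone (C2 and C3 both become ring atoms) and exo with respect to the allylsilane. The one new stereocentre, C4, is controlled by C5 through a chair: the trans-dioxolane can bridge only two equatorial oxygens, so O5 and O6 are equatorial and C5–H is axial. With the C7 arm equatorial, that axial C5–H is the group that nearly eclipses C4=C7 and faces the cis CH2SiMe3, so allylic 1,3-strain is minimal, whereas the chair with the arm axial puts the ring bond C5–C6 in that position. The step needs facial selectivity at C4 (arm trans to O5, cis to O6) and γ-regioselectivity; the ring fusion secures the first and silicon the second, and the ethyl group on aluminium scavenges protons that would otherwise cause protodesilylation.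

Step 15
Reactants: 19 cyclohexanone
Product: 21 C1–C2 enol triflate, via potassium enolate 20 (not isolated)
Conditions: KN(SiMe3)2, THF, −78 °C; PhNTf2, −78 → −20 °C
Reagents that add atoms: N-phenylbis(trifluoromethanesulfonimide), O=S(=O)(N(c1ccccc1)S(=O)(=O)C(F)(F)F)C(F)(F)F
Why: Kinetic deprotonation by a bulky amide takes a C2 proton rather than the hindered, kinetically less acidic α-alkoxy methine at C6; O-sulfonylation of the enolate fixes the C1=C2 position.

Step 16
Reactants: 21 enol triflate
Product: 22 1-methylcyclohexene (C1–CH3, C1=C2)
Conditions: MeMgBr, Fe(acac)3 (5 mol %), THF/NMP, −30 → 0 °C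
Reagents that add atoms: methylmagnesium bromide, C[Mg]Br
Why: Iron-catalysed Kumada-type cross-coupling of an alkenyl triflate with a methyl Grignard reagent; silyl ether, acetonide and the isolated alkenes do not react.

Step 17
Reactants: 22 silyl ether
Product: 23 C8 alcohol
Conditions: Bu4NF, THF, 0 → 23 °C
Reagents that add atoms: none
Why: Fluoride cleavage of the silyl ether; no ester is present yet, so the basic reagent cannot cause acyl migration.

Step 18
Reactants: 23 C8 alcohol; 24 angelic acid
Product: 26 C8 angelate, via mixed anhydride 25 (not isolated)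
Conditions: 24, 2,4,6-trichlorobenzoyl chloride, Et3N, PhMe, 23 °C; then 23, 75 °C
Reagents that add atoms: none
Why: Yamaguchi esterification through the mixed anhydride, run without a nucleophilic pyridine catalyst to limit Z→E isomerisation to the tiglate; C8–OH is the only free hydroxyl at this stage.

Step 19
Reactants: 26 acetonide
Product: 27 trans-5,6-diol
Conditions: AcOH/H2O (4:1), 35 °C
Reagents that add atoms: none
Why: Acid hydrolysis of the acetonide; a trans-fused dioxolane on a cyclohexene is strained and should cleave under conditions that leave the angelate and the alkenes untouched.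

Step 20
Reactants: 27 diol
Product: 28 5-hydroxy-6-ketone (α-hydroxy enone)
Conditions: activated MnO2 (15 equiv), CH2Cl2, 23 °C
Reagents that add atoms: none
Why: MnO2 oxidises only the allylic hydroxyl (C6), which differentiates the two ring oxygens by oxidation level; a trans-diol is a poor substrate for glycol cleavage.

Step 21
Reactants: 28 α-hydroxy enone; 29 (R)-2-methylbutanoic acid
Product: 30 6-keto 5-[(R)-2-methylbutanoate] with C5 inverted to (R)
Conditions: PPh3, DIAD, PhMe, 0 → 23 °C
Reagents that add atoms: none
Why: Mitsunobu esterification: the C5 alkoxyphosphonium ion is displaced by the carboxylate in an SN2 reaction accelerated by the adjacent carbonyl, with inversion, turning the equatorial C5–O (trans to the arm) into the axial ester (cis to the arm). The equatorial leaving group has no antiperiplanar hydrogen, which disfavours E2, and the acid is never activated at its own α-stereocentre.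

Step 22
Reactants: 30 keto diester
Product: 31 allylic alcohol with C4 chain, C5 ester and C6 hydroxyl all cis
Conditions: NaBH4, CeCl3·7H2O, MeOH, −78 °C; AcOH quench
Reagents that add atoms: none
Why: Luche 1,2-reduction: hydride adds to C6 anti to the axial C5 acyloxy group (Felkin–Anh; axial attack as in the reduction of carvone to cis-carveol), giving C6–OH cis to the ester and the arm. Low temperature and an acidic quench limit acyl migration.

Step 23
Reactants: 31 allylic alcohol
Product: 32 C1–C2 epoxy alcohol
Conditions: VO(acac)2 (5 mol %), t-BuOOH, CH2Cl2, 0 → 23 °C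
Reagents that add atoms: tert-butyl hydroperoxide, CC(C)(C)OO
Why: Hydroxyl-directed epoxidation: the vanadium alkoxide–peroxide complex delivers oxygen to the face of C1=C2 syn to C6–OH, setting C1 and C2; the other alkenes have no directing allylic hydroxyl.

Step 24
Reactants: 32 epoxy alcohol
Product: 33 target CNP0181486.1
Conditions: 1,2:4,5-di-O-isopropylidene-β-D-erythro-2,3-hexodiulo-2,6-pyranose (Shi ketone, 0.5 equiv), KHSO5 (Oxone), NaHCO3, MeCN/dimethoxymethane–aq. Na2EDTA, pH ca. 8, 0 °C
Reagents that add atoms: potassium peroxymonosulfate, OOS(=O)(=O)[O-].[K+]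
Why: Shi asymmetric epoxidation by the chiral dioxirane through a spiro transition state; the electron-rich trisubstituted C10=C11 should react far faster than the hindered C7=C14 or the angelate, and the D-fructose-derived ketone should give (R) at C10. The near-neutral buffer is chosen to suppress C5→C6 acyl migration.

## Compound list

1 | (4S,5S)-2,2-dimethyl-1,3-dioxolane-4,5-dimethanol ((+)-2,3-O-isopropylidene-L-threitol) | OC[C@@H]1OC(C)(C)O[C@H]1CO | starting material
2 | [(4S,5S)-5-{[(4-methoxybenzyl)oxy]methyl}-2,2-dimethyl-1,3-dioxolan-4-yl]methanol | COc1ccc(COC[C@@H]2OC(C)(C)O[C@H]2CO)cc1 | intermediate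
3 | (4R,5S)-5-{[(4-methoxybenzyl)oxy]methyl}-2,2-dimethyl-1,3-dioxolane-4-carbaldehyde | COc1ccc(COC[C@@H]2OC(C)(C)O[C@H]2C=O)cc1 | intermediate
4 | (4S,5S)-4-ethynyl-5-{[(4-methoxybenzyl)oxy]methyl}-2,2-dimethyl-1,3-dioxolane | COc1ccc(COC[C@@H]2OC(C)(C)O[C@H]2C#C)cc1 | intermediate
5 | 4-methylpent-3-enoic acid | CC(C)=CCC(=O)O | starting material
6 | N-methoxy-N,4-dimethylpent-3-enamide | CON(C)C(=O)CC=C(C)C | intermediate
7 | lithium acetylide of 4 | COc1ccc(COC[C@@H]2OC(C)(C)O[C@H]2C#C[Li])cc1 | intermediate
8 | ynone (C1 O-PMB, trans-acetonide, C4≡C7, C8 ketone) | COc1ccc(COC[C@@H]2OC(C)(C)O[C@H]2C#CC(=O)CC=C(C)C)cc1 | intermediate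
9 | (8S)-propargylic alcohol | COc1ccc(COC[C@@H]2OC(C)(C)O[C@H]2C#C[C@H](CC=C(C)C)O)cc1 | intermediate
10 | (Z)-C7-tributylstannyl allylic alcohol | COc1ccc(COC[C@@H]2OC(C)(C)O[C@H]2/C=C(\[Sn](CCCC)(CCCC)CCCC)[C@H](CC=C(C)C)O)cc1 | intermediate
11 | (Z)-C7-iodo allylic alcohol | COc1ccc(COC[C@@H]2OC(C)(C)O[C@H]2/C=C(\I)[C@H](CC=C(C)C)O)cc1 | intermediate
12 | C8 tert-butyldimethylsilyl ether of 11 | COc1ccc(COC[C@@H]2OC(C)(C)O[C@H]2/C=C(\I)[C@H](CC=C(C)C)O[Si](C)(C)C(C)(C)C)cc1 | intermediate
13 | C1 primary alcohol with (Z)-alkenyl iodide | OC[C@@H]1OC(C)(C)O[C@H]1/C=C(\I)[C@H](CC=C(C)C)O[Si](C)(C)C(C)(C)C | intermediate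
14 | (trimethylsilyl)methylmagnesium chloride | C[Si](C)(C)C[Mg]Cl | starting material
15 | (Z)-allylsilane primary alcohol | OC[C@@H]1OC(C)(C)O[C@H]1/C=C(\C[Si](C)(C)C)[C@H](CC=C(C)C)O[Si](C)(C)C(C)(C)C | intermediate
16 | C1 aldehyde | O=C[C@@H]1OC(C)(C)O[C@H]1/C=C(\C[Si](C)(C)C)[C@H](CC=C(C)C)O[Si](C)(C)C(C)(C)C | intermediate
17 | C1 vinyl carbinol (C1 epimers) | C=CC(O)[C@@H]1OC(C)(C)O[C@H]1/C=C(\C[Si](C)(C)C)[C@H](CC=C(C)C)O[Si](C)(C)C(C)(C)C | intermediate
18 | allylsilane vinyl ketone (5S,6R,8S) | C=CC(=O)[C@@H]1OC(C)(C)O[C@H]1/C=C(\C[Si](C)(C)C)[C@H](CC=C(C)C)O[Si](C)(C)C(C)(C)C | intermediate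
19 | cyclohexanone (4S,5S,6R,8S), trans-fused acetonide | C=C([C@H](CC=C(C)C)O[Si](C)(C)C(C)(C)C)[C@@H]1CCC(=O)[C@@H]2OC(C)(C)O[C@@H]12 | intermediate
20 | potassium C1–C2 enolate of 19 | C=C([C@H](CC=C(C)C)O[Si](C)(C)C(C)(C)C)[C@@H]1CC=C(O[K])[C@@H]2OC(C)(C)O[C@@H]12 | intermediate
21 | C1–C2 enol triflate | C=C([C@H](CC=C(C)C)O[Si](C)(C)C(C)(C)C)[C@@H]1CC=C(OS(=O)(=O)C(F)(F)F)[C@@H]2OC(C)(C)O[C@@H]12 | intermediate
22 | 1-methylcyclohexene acetonide silyl ether | C=C([C@H](CC=C(C)C)O[Si](C)(C)C(C)(C)C)[C@@H]1CC=C(C)[C@@H]2OC(C)(C)O[C@@H]12 | intermediate
23 | C8 alcohol | C=C([C@H](CC=C(C)C)O)[C@@H]1CC=C(C)[C@@H]2OC(C)(C)O[C@@H]12 | intermediate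
24 | angelic acid ((Z)-2-methylbut-2-enoic acid) | C/C=C(/C)C(=O)O | starting material
25 | angelic 2,4,6-trichlorobenzoic anhydride | C/C=C(/C)C(=O)OC(=O)c1c(Cl)cc(Cl)cc1Cl | intermediate
26 | C8 angelate acetonide | C=C([C@H](CC=C(C)C)OC(=O)/C(C)=C\C)[C@@H]1CC=C(C)[C@@H]2OC(C)(C)O[C@@H]12 | intermediate
27 | trans-5,6-diol | C=C([C@H](CC=C(C)C)OC(=O)/C(C)=C\C)[C@@H]1CC=C(C)[C@H](O)[C@H]1O | intermediate
28 | 5-hydroxy-6-ketone (α-hydroxy enone, 5S) | C=C([C@H](CC=C(C)C)OC(=O)/C(C)=C\C)[C@@H]1CC=C(C)C(=O)[C@H]1O | intermediate
29 | (R)-2-methylbutanoic acid | CC[C@@H](C)C(=O)O | starting material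
30 | 6-keto 5-[(R)-2-methylbutanoate] (5R) | C=C([C@H](CC=C(C)C)OC(=O)/C(C)=C\C)[C@@H]1CC=C(C)C(=O)[C@@H]1OC(=O)[C@H](C)CC | intermediate
31 | ring allylic alcohol with both esters | C=C([C@H](CC=C(C)C)OC(=O)/C(C)=C\C)[C@@H]1CC=C(C)[C@H](O)[C@@H]1OC(=O)[C@H](C)CC | intermediate
32 | C1–C2 epoxy alcohol | C=C([C@H](CC=C(C)C)OC(=O)/C(C)=C\C)[C@@H]1C[C@@H]2O[C@]2(C)[C@H](O)[C@@H]1OC(=O)[C@H](C)CC | intermediate
33 | CNP0181486.1 | C=C([C@H](C[C@H]1OC1(C)C)OC(=O)/C(C)=C\C)[C@@H]1C[C@@H]2O[C@]2(C)[C@H](O)[C@@H]1OC(=O)[C@H](C)CC | target

## Step count and least certain steps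

Total: 24 steps. Longest linear sequence: 23 steps (steps 1–3 and 5–24; step 4 is a one-step branch).

**Step 14 (key step).** The trans-fused ring is more strained than a cis-fused one, so closure may be slow and protodesilylation or polymerisation of the vinyl ketone may win. The Lewis acid may also open the strained acetonide, or the C5 oxygen may add to the activated enone. Facial selectivity could erode if a boat pathway intervenes or if the remote C8 centre is mismatched. Fallback: from 18, 1,2-addition of MeMgBr in the presence of CeCl3 should give the tertiary allylic alcohol F1. Ionisation with BF3·OEt2 at −78 °C would give the C1–C2–C3 allyl cation, which the allylsilane captures at C3 through the same chair (cation–allylsilane cyclisation). This forms C3–C4 and gives the methylcyclohexene 22 directly, so the route is rejoined at 22 and steps 15 and 16 are not needed.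

**Step 21.** With a weakly acidic aliphatic acid and a hindered carbinol, substitution may be slow. Enolisation of the α-ketol, elimination, or esterification with retention through an acyloxyphosphonium pathway could then take over. Fallback: from 28, sulfonylation with Tf2O and pyridine at −78 °C should give the α-keto triflate F2, a separately activated electrophile without a basic betaine present. Displacement with cesium (R)-2-methylbutanoate and 18-crown-6 in toluene then gives 30 with inversion.

**Step 15.** Deprotonation at C6 could compete (its proton is axial in 19), followed by β-elimination of the C5 oxygen or formation of the wrong enol triflate. Fallback: from 19, condensation with 2,4,6-triisopropylbenzenesulfonyl hydrazide should give the hydrazone F3, whose sulfonamide nitrogen lies on the less hindered C2 side. A Shapiro reaction (n-BuLi, 2.2 equiv) deprotonates syn to it and gives the C1 alkenyllithium, and methyl iodide then delivers 22.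

**Step 20.** Over-oxidation, glycol cleavage or isomerisation of the α-ketol could lower the material balance. Fallback: from 27, the more accessible allylic C6 hydroxyl is silylated selectively (Et3SiCl, imidazole, −40 °C) to the C6 triethylsilyl ether F4. Mitsunobu esterification of C5–OH with 29 gives the inverted ester F5, and buffered HF·pyridine frees C6–OH to give 31. This keeps the original C6 centre and leaves out steps 20–22.

**Step 24.** The buffer may still promote acyl migration from C5 to C6 in the cis hydroxy ester. Catalyst control over the remote C10 may be incomplete, or C7=C14 may be attacked. Fallback: the order of the endgame is changed so that the dioxirane meets no free hydroxyl. From 30, Shi epoxidation gives the epoxy keto diester F6, Luche reduction gives the epoxy allylic alcohol F7, and the directed epoxidation with VO(acac)2 and t-BuOOH then gives 33.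

## Further compounds

F1 | step 14 | tertiary allylic alcohol from methyl addition to 18 (C1 epimers) | C=CC(C)(O)[C@@H]1OC(C)(C)O[C@H]1/C=C(\C[Si](C)(C)C)[C@H](CC=C(C)C)O[Si](C)(C)C(C)(C)C
F2 | step 21 | α-keto triflate of 28 | C=C([C@H](CC=C(C)C)OC(=O)/C(C)=C\C)[C@@H]1CC=C(C)C(=O)[C@H]1OS(=O)(=O)C(F)(F)F
F3 | step 15 | 2,4,6-triisopropylbenzenesulfonyl hydrazone of 19 | C=C([C@H](CC=C(C)C)O[Si](C)(C)C(C)(C)C)[C@@H]1CCC(=NNS(=O)(=O)c3c(C(C)C)cc(C(C)C)cc3C(C)C)[C@@H]2OC(C)(C)O[C@@H]12
F4 | step 20 | C6 triethylsilyl ether of diol 27 | C=C([C@H](CC=C(C)C)OC(=O)/C(C)=C\C)[C@@H]1CC=C(C)[C@H](O[Si](CC)(CC)CC)[C@H]1O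
F5 | step 20 | C6 triethylsilyl ether of 31 | C=C([C@H](CC=C(C)C)OC(=O)/C(C)=C\C)[C@@H]1CC=C(C)[C@H](O[Si](CC)(CC)CC)[C@@H]1OC(=O)[C@H](C)CC
F6 | step 24 | C10–C11 epoxide of keto diester 30 | C=C([C@H](C[C@H]1OC1(C)C)OC(=O)/C(C)=C\C)[C@@H]1CC=C(C)C(=O)[C@@H]1OC(=O)[C@H](C)CC
F7 | step 24 | C10–C11 epoxide of allylic alcohol 31 | C=C([C@H](C[C@H]1OC1(C)C)OC(=O)/C(C)=C\C)[C@@H]1CC=C(C)[C@H](O)[C@@H]1OC(=O)[C@H](C)CC
A1 | alternative 1 | 4-iodotoluene | Cc1ccc(I)cc1
A2 | alternative 1 | (1S,2S)-3-iodo-6-methylcyclohexa-3,5-diene-1,2-diol | IC1=CC=C(C)[C@H](O)[C@@H]1O
A3 | alternative 2 | (E)-1-acetoxy-3-methylbuta-1,3-diene | CC(=O)O/C=C/C(C)=C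
A4 | alternative 2 | 3-acryloyloxazolidin-2-one | C=CC(=O)N1CCOC1=O
A5 | alternative 2 | cis-2-acetoxy-4-methylcyclohex-3-ene-1-carbonyl oxazolidinone | O=C(N1CCOC1=O)[C@@H]2CCC(C)=C[C@@H]2OC(C)=O
A6 | alternative 3 | open-chain (Z)-alkenyl iodide aldehyde with both esters | C=C([C@H](CC=C(C)C)OC(=O)/C(C)=C\C)[C@H](C/C=C(/C)I)[C@H](C=O)OC(=O)[C@H](C)CC
A7 | alternative 3 | ring allylic alcohol with both esters | C=C([C@H](CC=C(C)C)OC(=O)/C(C)=C\C)[C@@H]1CC=C(C)[C@H](O)[C@@H]1OC(=O)[C@H](C)CC
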